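**Retrosynthetic overview**
1. GA32 ⇐ 12,15-dioxo-GA3: the 12α- and 15β-carbinols are both set in the last step by one hydride reduction.
2. The diketone ⇐ a 12β-hydroxy-GA3 derivative, by SeO2 allylic oxidation at C15 and oxidation of both secondary carbinols.
3. The 12β-hydroxy-16-ene ⇐ a 17-nor-16-ketone by methylenation; ring D of that ketone is re-closed (C13–C16) by an N-heterocyclic-carbene-catalysed crossed benzoin of a seco keto-aldehyde.
4. The keto-aldehyde ⇐ a ring-D-opened C13 ketone, which allows enolate hydroxylation at C12; that ketone ⇐ GA3 by ozonolysis of the 16-ene, reduction and glycol cleavage.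
5. Rings A, B, C and the lactone come intact from gibberellic acid; order of events: ring D opened, C12 oxygenated, ring D re-formed, C15 oxygenated.

Assumption: gibberellic acid (GA3), a bulk fermentation product, counts as a commercially available starting material, so this is a semisynthesis; atom numbering and α/β follow gibberellane usage (12α = axial on ring C, anti to the C15–C16 bridge; 15β = endo, facing the C9–C11–C12 bridge).

**Step 1**
Reactants: 1 gibberellic acid (GA3)
Product: 2 GA3 methyl ester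
Conditions: Me3SiCHN2, toluene/MeOH 4:1, 0 °C → rt
Reagents that add atoms: trimethylsilyldiazomethane C[Si](C)(C)C=[N+]=[N-]
Why: Diazoalkane O-methylation of the carboxylic acid (proton transfer, then SN2 on the methyldiazonium ion) runs under neutral conditions, so the base- and acid-labile ring A allylic lactone and all stereocentres are untouched.

**Step 2**
Reactants: 2 GA3 methyl ester
Product: 3 3-O-TBS-GA3 methyl ester
Conditions: t-BuMe2SiCl, imidazole, DMF, 35 °C
Reagents that add atoms: tert-butyldimethylsilyl chloride CC(C)(C)[Si](C)(C)Cl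
Why: Silyl ether formation is selective for the only secondary alcohol because the bridgehead tertiary 13-OH does not react with the silyl chloride, and capping the C3 oxygen blocks the alkoxide-triggered lactone rearrangement of ring A in the basic steps that follow.

**Step 3**
Reactants: 3 3-O-TBS-GA3 methyl ester
Product: 5 3-O-TBS-17-nor-16β-hydroxy-GA3 methyl ester (13,16-diol; 16-OH endo), via 17-nor-16-ketone 4 (not isolated)
Conditions: O3 (1 equiv, indicator end point), pyridine, CH2Cl2/MeOH, −78 °C; Me2S; then NaBH4, −78 → 0 °C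
Reagents that add atoms: ozone [O-][O+]=O
Why: Ozonolysis (Criegee cleavage) picks the electron-rich 1,1-disubstituted C16 alkene over the C1 alkene that is deactivated by two allylic C–O bonds, and NaBH4 then reduces the cyclopentanone from the exo face (side of the C14 bridge) to the endo carbinol, a centre that is destroyed again in step 4.

**Step 4**
Reactants: 5 the 13,16-diol
Product: 7 keto-acetal (3-O-TBS-17-nor-13,16-seco-GA3 methyl ester; C13 ketone; C16 dimethyl acetal), via keto-aldehyde 6 (not isolated)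
Conditions: Pb(OAc)4, CH2Cl2, 0 °C; filter, concentrate; then HC(OMe)3 (1.2 equiv), pyridinium p-toluenesulfonate (10 mol%), MeOH, rt
Reagents that add atoms: trimethyl orthoformate COC(OC)OC, methanol CO
Why: Criegee glycol cleavage breaks the C13–C16 bond to unveil the C13 ketone that will activate C12, and the aldehyde is at once masked by acid-catalysed acetalisation, which is much faster for an aldehyde than for the ring C ketone and forestalls intramolecular aldol reaction.

**Step 5**
Reactants: 7 keto-acetal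
Product: 8 12β-hydroxy keto-acetal
Conditions: NaN(SiMe3)2 (1.1 equiv), THF, −78 °C; then 2-(phenylsulfonyl)-3-phenyloxaziridine, −78 °C; AcOH quench
Reagents that add atoms: 2-(phenylsulfonyl)-3-phenyloxaziridine (Davis oxaziridine) O=S(=O)(c1ccccc1)N1OC1c1ccccc1
Why: Kinetic enolisation goes to C12 because C14 is neopentylic (next to quaternary C8), and Davis oxidation of the enolate delivers oxygen to the β-face, opposite the syn-axial C9–C10 bond that blocks the α-face, to give the 12β-carbinol, a provisional centre that is re-set in step 13.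

**Step 6**
Reactants: 8 12β-hydroxy keto-acetal
Product: 9 12β-triethylsilyloxy keto-aldehyde
Conditions: Et3SiOTf (3 equiv), 2,4,6-collidine (4.5 equiv), CH2Cl2, 0 °C; then H2O, 0 °C → rt
Reagents that add atoms: triethylsilyl trifluoromethanesulfonate CC[Si](CC)(CC)OS(=O)(=O)C(F)(F)F, water O
Why: The silyl triflate silylates the free carbinol and, with collidine, converts the dimethyl acetal through a collidinium intermediate into the aldehyde on addition of water (chemoselective acetal cleavage that leaves silyl ethers and the ketone alone), with no stereocentre touched.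

**Step 7**
Reactants: 9 12β-triethylsilyloxy keto-aldehyde
Product: 10 3-O-TBS-12β-triethylsilyloxy-17-nor-16-oxo-GA3 methyl ester (ring D re-closed; 13-OH)
Conditions: 2-(pentafluorophenyl)-6,7-dihydro-5H-pyrrolo[2,1-c][1,2,4]triazol-2-ium tetrafluoroborate (15 mol%), Et3N (15 mol%), toluene, rt
Reagents that add atoms: none
Why: Intramolecular crossed benzoin reaction under N-heterocyclic carbene catalysis, in which the Breslow intermediate formed at C16 adds to the C13 ketone; because the two-carbon tether on C8 can reach C13 only from its own (β) face, the bicyclo[3.2.1]octane closes with the natural C13 configuration (13-OH exocyclic at the bridgehead).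

**Step 8**
Reactants: 10 the 17-nor-16-ketone
Product: 12 3-O-TBS-12β-hydroxy-GA3 methyl ester, via 12-O-TES 16-ene 11 (not isolated)
Conditions: Zn, CH2Br2, TiCl4 (pre-formed Lombardo reagent), THF/CH2Cl2, 0 °C → rt; NaHCO3 work-up; then pyridinium p-toluenesulfonate, MeOH, rt
Reagents that add atoms: dibromomethane BrCBr
Why: Lombardo methylenation is non-basic, so the α-ketol neither rearranges (acyloin shift) nor epimerises and esters and lactone are ignored, and mild acid methanolysis then removes only the triethylsilyl ether, the hindered TBS ether being far slower.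

**Step 9**
Reactants: 12 3-O-TBS-12β-hydroxy-GA3 methyl ester
Product: 13 3-O-TBS-12β,15α-dihydroxy-GA3 methyl ester
Conditions: SeO2 (0.5 equiv), t-BuOOH (3 equiv), CH2Cl2, 0 °C → rt
Reagents that add atoms: tert-butyl hydroperoxide CC(C)(C)OO, selenium dioxide O=[Se]=O
Why: SeO2 allylic oxidation (Riley oxidation: ene reaction then [2,3]-sigmatropic shift) can only functionalise C15, the sole allylic CH2 of the reactive 1,1-disubstituted alkene, and delivers oxygen on the exo face (15α), a provisional centre that is erased in step 11.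

**Step 10**
Reactants: 13 3-O-TBS-12β,15α-dihydroxy-GA3 methyl ester
Product: 14 3-O-TBS-12β,15α-dihydroxy-GA3 (free C7 acid)
Conditions: LiSPr (10 equiv), HMPA, rt; then cold dilute HCl to pH 3
Reagents that add atoms: none
Why: SN2 O-demethylation by the soft thiolate in HMPA cleaves the hindered methyl ester without hydroxide, which would destroy ring A, and is placed before any enone exists so that no conjugate addition can occur; no stereocentre changes.

**Step 11**
Reactants: 14 the triol acid
Product: 15 3-O-TBS-12,15-dioxo-GA3 (13-hydroxy-12-ketone; 16-en-15-one)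
Conditions: 2-iodoxybenzoic acid (IBX, 4 equiv), DMSO, rt
Reagents that add atoms: none
Why: IBX oxidation converts both secondary carbinols (C12 to the α-ketol without glycol cleavage, allylic C15 to the exo-methylene enone) while the tertiary 13-OH, the silyl ether and the acid are inert, erasing both provisional stereocentres.

**Step 12**
Reactants: 15 3-O-TBS-12,15-dioxo-GA3
Product: 16 12,15-dioxo-GA3
Conditions: HF·pyridine, THF/pyridine, 0 °C → rt
Reagents that add atoms: none
Why: Fluoride-mediated desilylation under weakly acidic conditions frees the 3-OH without ever generating the 3-alkoxide that would trigger lactone migration, and does not affect the enone or the α-ketol.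

**Step 13**
Reactants: 16 12,15-dioxo-GA3
Product: 17 GA32 (12α,15β-dihydroxy-GA3)
Conditions: NaBH4, CeCl3·7H2O, MeOH, −78 → −40 °C; AcOH quench; reverse-phase chromatography
Reagents that add atoms: none
Why: Luche reduction, in which hydride adds 1,2 to the enone from the exo face of C15 (the side of the one-carbon C14 bridge, the endo face being screened by the C9–C11–C12 bridge) to give the endo 15β-alcohol, while the C12 ketone is attacked equatorially from the β-side because the axial α-trajectory is blocked by the syn-axial C9–C10 bond, giving the axial 12α-alcohol.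

**Compound list**
1 | gibberellic acid (GA3) | C=C1C[C@]23C[C@@]1(O)CC[C@H]2[C@@]12C=C[C@H](O)[C@@](C)(C(=O)O1)[C@H]2[C@@H]3C(=O)O | starting material
2 | GA3 methyl ester | C=C1C[C@]23C[C@@]1(O)CC[C@H]2[C@@]12C=C[C@H](O)[C@@](C)(C(=O)O1)[C@H]2[C@@H]3C(=O)OC | intermediate
3 | 3-O-TBS-GA3 methyl ester | C=C1C[C@]23C[C@@]1(O)CC[C@H]2[C@@]12C=C[C@H](O[Si](C)(C)C(C)(C)C)[C@@](C)(C(=O)O1)[C@H]2[C@@H]3C(=O)OC | intermediate
4 | 3-O-TBS-17-nor-16-oxo-GA3 methyl ester (13-hydroxy-16-ketone) | O=C1C[C@]23C[C@@]1(O)CC[C@H]2[C@@]12C=C[C@H](O[Si](C)(C)C(C)(C)C)[C@@](C)(C(=O)O1)[C@H]2[C@@H]3C(=O)OC | intermediate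
5 | 3-O-TBS-17-nor-16β-hydroxy-GA3 methyl ester (13,16-diol, 16-OH endo) | O[C@H]1C[C@]23C[C@@]1(O)CC[C@H]2[C@@]12C=C[C@H](O[Si](C)(C)C(C)(C)C)[C@@](C)(C(=O)O1)[C@H]2[C@@H]3C(=O)OC | intermediate
6 | 3-O-TBS-17-nor-13,16-seco-GA3 methyl ester, C13 ketone, C16 aldehyde (ring C cyclohexanone with CH2CHO on C8) | O=CC[C@]23CC(=O)CC[C@H]2[C@@]12C=C[C@H](O[Si](C)(C)C(C)(C)C)[C@@](C)(C(=O)O1)[C@H]2[C@@H]3C(=O)OC | intermediate
7 | keto-acetal: as 6 but C16 as dimethyl acetal | COC(OC)C[C@]23CC(=O)CC[C@H]2[C@@]12C=C[C@H](O[Si](C)(C)C(C)(C)C)[C@@](C)(C(=O)O1)[C@H]2[C@@H]3C(=O)OC | intermediate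
8 | 12β-hydroxy keto-acetal (OH on C12, cis to the C9 hydrogen and the C8 side chain) | COC(OC)C[C@]23CC(=O)[C@H](O)C[C@H]2[C@@]12C=C[C@H](O[Si](C)(C)C(C)(C)C)[C@@](C)(C(=O)O1)[C@H]2[C@@H]3C(=O)OC | intermediate
9 | 12β-triethylsilyloxy keto-aldehyde | O=CC[C@]23CC(=O)[C@H](O[Si](CC)(CC)CC)C[C@H]2[C@@]12C=C[C@H](O[Si](C)(C)C(C)(C)C)[C@@](C)(C(=O)O1)[C@H]2[C@@H]3C(=O)OC | intermediate
10 | 3-O-TBS-12β-triethylsilyloxy-17-nor-16-oxo-GA3 methyl ester | O=C1C[C@]23C[C@@]1(O)[C@H](O[Si](CC)(CC)CC)C[C@H]2[C@@]12C=C[C@H](O[Si](C)(C)C(C)(C)C)[C@@](C)(C(=O)O1)[C@H]2[C@@H]3C(=O)OC | intermediate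
11 | 3-O-TBS-12β-triethylsilyloxy-GA3 methyl ester (16-ene restored) | C=C1C[C@]23C[C@@]1(O)[C@H](O[Si](CC)(CC)CC)C[C@H]2[C@@]12C=C[C@H](O[Si](C)(C)C(C)(C)C)[C@@](C)(C(=O)O1)[C@H]2[C@@H]3C(=O)OC | intermediate
12 | 3-O-TBS-12β-hydroxy-GA3 methyl ester | C=C1C[C@]23C[C@@]1(O)[C@H](O)C[C@H]2[C@@]12C=C[C@H](O[Si](C)(C)C(C)(C)C)[C@@](C)(C(=O)O1)[C@H]2[C@@H]3C(=O)OC | intermediate
13 | 3-O-TBS-12β,15α-dihydroxy-GA3 methyl ester | C=C1[C@H](O)[C@]23C[C@@]1(O)[C@H](O)C[C@H]2[C@@]12C=C[C@H](O[Si](C)(C)C(C)(C)C)[C@@](C)(C(=O)O1)[C@H]2[C@@H]3C(=O)OC | intermediate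
14 | 3-O-TBS-12β,15α-dihydroxy-GA3 (free acid) | C=C1[C@H](O)[C@]23C[C@@]1(O)[C@H](O)C[C@H]2[C@@]12C=C[C@H](O[Si](C)(C)C(C)(C)C)[C@@](C)(C(=O)O1)[C@H]2[C@@H]3C(=O)O | intermediate
15 | 3-O-TBS-12,15-dioxo-GA3 | C=C1C(=O)[C@]23C[C@@]1(O)C(=O)C[C@H]2[C@@]12C=C[C@H](O[Si](C)(C)C(C)(C)C)[C@@](C)(C(=O)O1)[C@H]2[C@@H]3C(=O)O | intermediate
16 | 12,15-dioxo-GA3 | C=C1C(=O)[C@]23C[C@@]1(O)C(=O)C[C@H]2[C@@]12C=C[C@H](O)[C@@](C)(C(=O)O1)[C@H]2[C@@H]3C(=O)O | intermediate
17 | GA32 (12α,15β-dihydroxy-GA3) | C=C1[C@@H](O)[C@]23C[C@@]1(O)[C@@H](O)C[C@H]2[C@@]12C=C[C@H](O)[C@@](C)(C(=O)O1)[C@H]2[C@@H]3C(=O)O | target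

**Totals**
Total step count: 13 (three of them telescoped through unisolated intermediates 4, 6 and 11). Longest linear sequence: 13 steps from gibberellic acid.

**Steps most likely to fail, with fallbacks**

Step 5 (enolate hydroxylation). Risks are C14 versus C12 enolisation, addition of the enolate to the sulfonimine by-product, and over-oxidation. The fallback sets out from 7 and uses a Rubottom sequence in place of direct enolate oxidation. Ketone 7 is deprotonated with LiN(iPr)2 in the presence of Me3SiCl (THF, −78 °C), and the C12–C13 trimethylsilyl enol ether F1 is isolated so that its regiochemistry can be checked. Oxidation of the enol ether with dimethyldioxirane (acetone/CH2Cl2, −78 °C) on the same β-face gives, after silyl migration, the 12β-trimethylsilyloxy ketone F2. Brief citric acid treatment in aqueous MeOH then removes the trimethylsilyl group, and the route is rejoined at 8.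

Step 7 (benzoin closure of the bridged ring). Risks are a slow or reversible closure onto the hindered ketone and a competing aldol reaction of the C12 enolate with the aldehyde. The fallback sets out from 9 and closes ring D reductively instead. SmI2 (THF, t-BuOH, −78 °C) reduces the aldehyde first to its ketyl, which adds to the C13 ketone (pinacol cyclisation) to give the 13,16-diol F3, whose 16-OH is expected exo, cis to the bridgehead 13-OH. Oxidation of the secondary C16 carbinol of this diol with IBX then gives the α-ketol, and the route is rejoined at 10.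

Step 13 (double reduction). Risks are the wrong face at C12, or conjugate reduction of the enone if conditions have to be forced. The fallback sets out from 12 and sets the two centres separately.
IBX (DMSO) oxidises the only secondary carbinol of 12 to give the 12-ketone F4.
LiBH(s-Bu)3 (THF, −78 °C), too bulky for the axial trajectory and usable here because no enone is present, then gives the 12α-alcohol F5.
SeO2/t-BuOOH hydroxylates C15 to give the 12α,15α-diol F6, and LiSPr/HMPA cleaves the methyl ester to give the free acid F7.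
MnO2 (CH2Cl2) oxidises only the allylic C15 carbinol to give the 12α-hydroxy enone F8.
HF·pyridine removes the silyl group to give the 12α-hydroxy-15-oxo acid F9.
Luche reduction of the single remaining ketone then gives the target, and the route is rejoined at 17.

**Further compounds**
F1 | step 5 | C12–C13 trimethylsilyl enol ether of keto-acetal 7 | COC(OC)C[C@]23CC(O[Si](C)(C)C)=CC[C@H]2[C@@]12C=C[C@H](O[Si](C)(C)C(C)(C)C)[C@@](C)(C(=O)O1)[C@H]2[C@@H]3C(=O)OC
F2 | step 5 | 12β-trimethylsilyloxy keto-acetal | COC(OC)C[C@]23CC(=O)[C@H](O[Si](C)(C)C)C[C@H]2[C@@]12C=C[C@H](O[Si](C)(C)C(C)(C)C)[C@@](C)(C(=O)O1)[C@H]2[C@@H]3C(=O)OC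
F3 | step 7 | 3-O-TBS-12β-triethylsilyloxy-17-nor-16α-hydroxy-GA3 methyl ester (13,16-diol, 16-OH exo) | O[C@@H]1C[C@]23C[C@@]1(O)[C@H](O[Si](CC)(CC)CC)C[C@H]2[C@@]12C=C[C@H](O[Si](C)(C)C(C)(C)C)[C@@](C)(C(=O)O1)[C@H]2[C@@H]3C(=O)OC
F4 | step 13 | 3-O-TBS-12-oxo-GA3 methyl ester | C=C1C[C@]23C[C@@]1(O)C(=O)C[C@H]2[C@@]12C=C[C@H](O[Si](C)(C)C(C)(C)C)[C@@](C)(C(=O)O1)[C@H]2[C@@H]3C(=O)OC
F5 | step 13 | 3-O-TBS-12α-hydroxy-GA3 methyl ester | C=C1C[C@]23C[C@@]1(O)[C@@H](O)C[C@H]2[C@@]12C=C[C@H](O[Si](C)(C)C(C)(C)C)[C@@](C)(C(=O)O1)[C@H]2[C@@H]3C(=O)OC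
F6 | step 13 | 3-O-TBS-12α,15α-dihydroxy-GA3 methyl ester | C=C1[C@H](O)[C@]23C[C@@]1(O)[C@@H](O)C[C@H]2[C@@]12C=C[C@H](O[Si](C)(C)C(C)(C)C)[C@@](C)(C(=O)O1)[C@H]2[C@@H]3C(=O)OC
F7 | step 13 | 3-O-TBS-12α,15α-dihydroxy-GA3 (free acid) | C=C1[C@H](O)[C@]23C[C@@]1(O)[C@@H](O)C[C@H]2[C@@]12C=C[C@H](O[Si](C)(C)C(C)(C)C)[C@@](C)(C(=O)O1)[C@H]2[C@@H]3C(=O)O
F8 | step 13 | 3-O-TBS-12α-hydroxy-15-oxo-GA3 | C=C1C(=O)[C@]23C[C@@]1(O)[C@@H](O)C[C@H]2[C@@]12C=C[C@H](O[Si](C)(C)C(C)(C)C)[C@@](C)(C(=O)O1)[C@H]2[C@@H]3C(=O)O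
F9 | step 13 | 12α-hydroxy-15-oxo-GA3 | C=C1C(=O)[C@]23C[C@@]1(O)[C@@H](O)C[C@H]2[C@@]12C=C[C@H](O)[C@@](C)(C(=O)O1)[C@H]2[C@@H]3C(=O)O
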